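# Maceneolignan H by late palladium aryl–oxygen coupling onto a lactate-derived erythro diol: synthesis design

## The problem

Maceneolignan H 17 is an open-chain 8-O-4' neolignan: the chain C7–C8–C9 carries ring A (3,4-dimethoxyphenyl) and an acetoxy group on C7, and the C8 oxygen is at the same time the phenolic oxygen at C4' of ring B (4-allyl-2,6-dimethoxyphenyl). No ring has to be closed; the skeleton is built by three connections, ring A–C7, C8–O–C4' and the allyl group at C1'. The two stereocentres are adjacent, C7 (R) and C8 (S), and stand erythro (1R,2S in the numbering of the propane chain). C8 with its oxygen and methyl group can be bought as (S)-lactic acid, and an oxygen on C8 beside a C7 ketone can steer hydride through a five-membered chelate, so C8 can control C7, whereas nothing comparable runs the other way. Several groups are fragile: C7 is benzylic, oxygen-bearing and para to a methoxy group, so acid ionises and epimerises it; the acetate does not survive bases, hydrides or organometallic reagents; the terminal allyl group moves into conjugation under metal hydrides and is lost on hydrogenation; and a carbonyl at C7 makes the C8 hydrogen enolisable. The enabling feature is that the ether oxygen sits on an sp2 carbon, C4' of ring B, between two methoxy groups. If O–C4' is the bond formed, a finished erythro alcohol can be O-arylated by palladium catalysis with no bond to C7 or C8 touched. The para position C1' can meanwhile carry an ester that activates C4'–Br and later becomes the allyl group.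

## Retrosynthesis

**C7 acetate, 17 ⇒ 16 ⇒ 15.** The acyl–oxygen bond at C7 is cut first. An acetate could not pass through carbonate base, hydride or Grignard chemistry, and next to a C8 alkoxide it would migrate. The C7 oxygen is therefore carried as the triisopropylsilyl ether 15 and released to alcohol 16 only at the end. The forward steps must be non-acidic so that C7 does not ionise.

**Allyl group, 15 ⇒ 13 + 14 and 13 ⇒ 12 ⇒ 11.** The allyl group is cut between the benzylic carbon and the vinyl carbon, giving benzylic bromide 13 and vinylmagnesium bromide 14. Cutting the aryl–CH2 bond instead would need a second halide on ring B that would compete in the palladium step. Carrying the allyl group through that step would expose it to palladium hydride and isomerisation. Bromide 13 goes back through alcohol 12 to methyl ester 11. The ester is the most useful spectator at C1' because it is para to C4' and electron-withdrawing.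

**Ether bond, the key cut, 11 ⇒ 9 + 10.** The O–C4' bond is cut, giving secondary alcohol 9 and commercial methyl 4-bromo-3,5-dimethoxybenzoate 10. The neighbouring cut, C8–O, would require an SN2 inversion at a secondary carbon flanked by a bulky benzylic centre, with elimination and aryl participation as competitors. The chosen cut leaves both stereocentres as spectators and detaches the whole of ring B with its substituents, fourteen heavy atoms, at once. The forward reaction must make C–O reductive elimination outrun β-hydride elimination, and the silyl group must stay on the C7 oxygen.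

**Differentiating the two oxygens, 9 ⇒ 8 ⇒ 7.** Alcohol 9 comes from benzyl ether 8, and 8 from alcohol 7 by silylation. Benzyl is chosen for C8 because it chelates, survives Grignard and hydride reagents, and leaves by neutral hydrogenolysis at a stage where no allyl group is present. Triisopropylsilyl is chosen for C7 because it is bulky, slow to migrate between vicinal oxygens and removable by fluoride.

**C7 stereocentre, 7 ⇒ 6.** The C7–H bond is cut, leading to α-benzyloxy ketone 6. Chelation-controlled hydride delivery to such ketones gives the anti (erythro) alcohol. Adding an aryl nucleophile to an α-alkoxy aldehyde would give the syn isomer under chelation and the anti isomer only through a less dependable open transition state.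

**Ring A–C7 bond, 6 ⇒ 3 + 5 and 5 ⇒ 4.** The ketone is cut at the aryl–carbonyl bond into Weinreb amide 3 and the Grignard reagent 5, which is made from 4-bromo-1,2-dimethoxybenzene 4. The Weinreb amide stops the addition at the ketone and holds the product as a magnesium chelate until quench, so C8 is not exposed to base as a free ketone.

**Chiral pool, 3 ⇒ 2 ⇒ 1.** Amide 3 comes from ester 2, and 2 from ethyl (S)-lactate 1 by O-benzylation. C8, its oxygen and its S configuration are bought. Benzylation under acid catalysis avoids an enolate and so avoids racemisation.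

## Roads not taken

Alternative 1: The cut is the C7–ring A bond. The Grignard reagent 5 would be transmetalated with ClTi(OiPr)3 to (3,4-dimethoxyphenyl)titanium triisopropoxide A3, and A3 would add to (S)-2-(4-allyl-2,6-dimethoxyphenoxy)propanal A2. A Felkin–Anh transition state would give (1R,2S)-2-(4-allyl-2,6-dimethoxyphenoxy)-1-(3,4-dimethoxyphenyl)propan-1-ol A1. A1 is identical with 16 and one acetylation from 17.
- Merits: A2 is about two steps from the chiral pool, the allyl group arrives already in place, and the whole route would be about four steps. On step count this road is clearly better than the chosen one.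
- Weak points: C7 of A1 is set by an open transition state next to a 2,6-dimethoxyphenoxy group that can also chelate the metal of A3, so erythro/threo selectivity is uncertain, and the two isomers of this series are hard to separate. A2 is an α-aryloxy aldehyde and racemises easily at C8.
- Comparison: the chosen plan offers a chelate-controlled ketone reduction, a C8 centre never placed alpha to an aldehyde, and a late ring B coupling that allows the aryl partner to be varied. It pays for this with roughly eight more steps.

Alternative 2: The cut removes the C7–O and C8–H bonds together and leads to the Z enol ether 5-bromo-2-{[(1Z)-1-(3,4-dimethoxyphenyl)prop-1-en-2-yl]oxy}-1,3-dimethoxybenzene A5. IpcBH2 would add suprafacially across C7=C8 of A5, with boron on C7, and NaOH/H2O2 would oxidise with retention to (1R,2S)-2-(4-bromo-2,6-dimethoxyphenoxy)-1-(3,4-dimethoxyphenyl)propan-1-ol A4. The aryl bromide of A4 would then be exchanged for allyl and C7 acetylated.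
- Merits: both stereocentres of A4 form in one step from the achiral A5, the erythro relationship follows strictly from Z geometry and syn addition, and no protecting groups are needed. The route would be shorter than the chosen one.
- Weak points: A5 is a trisubstituted Z aryl enol ether, and a geometrically pure sample is itself hard to make. The facial selectivity of a stoichiometric chiral borane on an enol ether with a bulky aryloxy group is not assured. After addition, boron on C7 lies beta to an aryloxide leaving group, so 1,2-elimination threatens.
- Comparison: the chosen plan is longer but takes its absolute configuration from lactate rather than from reagent control of unknown quality.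

Alternative 3: The cut is the C7–OAc bond. Ag2O (or DDQ) would oxidise 4-[(2S)-2-(4-allyl-2,6-dimethoxyphenoxy)propyl]-2-methoxyphenol A7 to the para-quinone methide 4-[(2S)-2-(4-allyl-2,6-dimethoxyphenoxy)propylidene]-2-methoxycyclohexa-2,5-dien-1-one A8. Acetic acid would add 1,6 at C7 of A8 to give (1R,2S)-2-(4-allyl-2,6-dimethoxyphenoxy)-1-(4-hydroxy-3-methoxyphenyl)propyl acetate A6. O-methylation of the phenol of A6 would then give 17.
- Merits: the road is biomimetic, installs the acetate directly and needs no protecting group at C7.
- Weak points: 1,2-induction from C8 in additions to quinone methides such as A8 is weak, and the addition is reversible, so an erythro/threo mixture is likely. A6 is a para-hydroxybenzylic acetate that expels acetate again as soon as the phenol is deprotonated, which is what the final methylation requires. DDQ also endangers the allyl group of A7.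
- Comparison: this road is probably shorter and avoids protecting groups, but it sets C7 reversibly. The chosen plan sets each stereocentre irreversibly by a dependable element.

Key step: step 7

## Route

Assumption: compounds 1, 4, 10 and 14 are taken as purchased. Neolignan numbering (C7, C8, C9; primed numbers for ring B) is used in the text; C7 and C8 are C1 and C2 of the propane chain in the systematic names.

Step 1
Reactants: 1 ethyl (S)-lactate
Product: 2 ethyl (2S)-2-(benzyloxy)propanoate
Conditions: BnOC(=NH)CCl3, TfOH (cat.), cyclohexane–CH2Cl2, rt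
Reagents that add atoms: benzyl 2,2,2-trichloroacetimidate, N=C(OCc1ccccc1)C(Cl)(Cl)Cl
Why: Acid-catalysed O-benzylation with a trichloroacetimidate is the standard base-free benzylation of α-hydroxy esters; no enolate forms, so C8 keeps its S configuration.

Step 2
Reactants: 2 ethyl (2S)-2-(benzyloxy)propanoate
Product: 3 (2S)-2-(benzyloxy)-N-methoxy-N-methylpropanamide
Conditions: MeNH(OMe)·HCl, iPrMgCl, THF, −20 → 0 °C
Reagents that add atoms: N,O-dimethylhydroxylamine hydrochloride, CNOC.Cl
Why: Weinreb amide formation by aminolysis of the ester with the chloromagnesium amide made in the flask is routine for lactate esters; the low temperature leaves the α-alkoxy stereocentre untouched.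

Step 3
Reactants: 3 (2S)-2-(benzyloxy)-N-methoxy-N-methylpropanamide; 4 4-bromo-1,2-dimethoxybenzene
Product: 6 (2S)-2-(benzyloxy)-1-(3,4-dimethoxyphenyl)propan-1-one, via (3,4-dimethoxyphenyl)magnesium bromide 5 (not isolated)
Conditions: Mg, THF, reflux (4 → 5); then 3, THF, 0 °C; aq. NH4Cl
Reagents that add atoms: none
Why: Aryl Grignard addition to a Weinreb amide stops at the ketone because the magnesium chelate of the tetrahedral adduct lasts until the quench; the ketone is never exposed to the basic reagent, which protects C8 from enolisation.

Step 4
Reactants: 6 (2S)-2-(benzyloxy)-1-(3,4-dimethoxyphenyl)propan-1-one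
Product: 7 (1R,2S)-2-(benzyloxy)-1-(3,4-dimethoxyphenyl)propan-1-ol
Conditions: Zn(BH4)2, Et2O, −30 → 0 °C; H2O
Reagents that add atoms: none
Why: Chelation-controlled (Cram chelate) reduction: zinc bridges the carbonyl and benzyloxy oxygens in a five-membered ring and hydride enters from the face of the C8 hydrogen, anti to the C9 methyl. This sets C7 as R, anti (erythro) to C8.

Step 5
Reactants: 7 (1R,2S)-2-(benzyloxy)-1-(3,4-dimethoxyphenyl)propan-1-ol
Product: 8 [(1R,2S)-2-(benzyloxy)-1-(3,4-dimethoxyphenyl)propoxy]triisopropylsilane
Conditions: TIPSOTf, 2,6-lutidine, CH2Cl2, 0 °C → rt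
Reagents that add atoms: triisopropylsilyl trifluoromethanesulfonate, CC(C)[Si](OS(=O)(=O)C(F)(F)F)(C(C)C)C(C)C
Why: Silylation of a hindered secondary alcohol with a silyl triflate and a hindered pyridine base is routine; the buffered medium does not ionise the benzylic C7–O bond, so the configuration holds.

Step 6
Reactants: 8 [(1R,2S)-2-(benzyloxy)-1-(3,4-dimethoxyphenyl)propoxy]triisopropylsilane
Product: 9 (1R,2S)-1-(3,4-dimethoxyphenyl)-1-(triisopropylsilyloxy)propan-2-ol
Conditions: H2 (1 atm), 10% Pd/C, EtOAc, rt
Reagents that add atoms: none
Why: Hydrogenolysis of an alkyl benzyl ether over palladium on carbon; in an aprotic solvent the secondary benzylic C7–O bond, shielded by the triisopropylsilyl group, should be cleaved far more slowly than the unhindered O–CH2Ph bond, and silyl ethers are inert.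

Step 7
Reactants: 9 (1R,2S)-1-(3,4-dimethoxyphenyl)-1-(triisopropylsilyloxy)propan-2-ol; 10 methyl 4-bromo-3,5-dimethoxybenzoate
Product: 11 methyl 4-{[(1R,2S)-1-(3,4-dimethoxyphenyl)-1-(triisopropylsilyloxy)propan-2-yl]oxy}-3,5-dimethoxybenzoate
Conditions: Pd2(dba)3 (2.5 mol%), RockPhos (7.5 mol%), Cs2CO3, toluene, 90 °C
Reagents that add atoms: none
Why: Zerovalent palladium carrying RockPhos inserts into the C4'–Br bond of 10, which the para ester makes electron-poor; alcohol 9 binds to the divalent arylpalladium bromide and is deprotonated by Cs2CO3 to the arylpalladium alkoxide; C–O reductive elimination then forms the O–C4' bond and returns zerovalent palladium. The closest known reaction type is the palladium-catalysed etherification of aryl bromides with secondary alcohols under bulky di-tert-butyl biaryl phosphines, which is established for ortho-substituted aryl halides. No ring is closed and no stereocentre is made: no bond to C7 or C8 is formed or broken, so the (1R,2S) configuration of 9 is carried over. The selectivity needed is reductive elimination ahead of β-hydride elimination of the C8 hydrogen; the bulk of the ligand, the electron-poor aryl group and the two ortho methoxy groups crowding the metal all favour reductive elimination. Because the alcohol is deprotonated on the metal by a weak, sparingly soluble base, little free alkoxide is present, which limits transesterification of the methyl ester and 1,2-silyl migration; the triisopropylsilyl group is chosen because it migrates least readily. A slight excess of 10 is used because 9 is the more valuable partner.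

Step 8
Reactants: 11 methyl 4-{[(1R,2S)-1-(3,4-dimethoxyphenyl)-1-(triisopropylsilyloxy)propan-2-yl]oxy}-3,5-dimethoxybenzoate
Product: 12 (4-{[(1R,2S)-1-(3,4-dimethoxyphenyl)-1-(triisopropylsilyloxy)propan-2-yl]oxy}-3,5-dimethoxyphenyl)methanol
Conditions: i-Bu2AlH, CH2Cl2, −78 → 0 °C; aq. potassium sodium tartrate
Reagents that add atoms: none
Why: Reduction of an aryl ester to the benzylic alcohol with excess i-Bu2AlH is standard; silyl and aryl ethers are inert to it.

Step 9
Reactants: 12 (4-{[(1R,2S)-1-(3,4-dimethoxyphenyl)-1-(triisopropylsilyloxy)propan-2-yl]oxy}-3,5-dimethoxyphenyl)methanol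
Product: 13 {(1R,2S)-2-[4-(bromomethyl)-2,6-dimethoxyphenoxy]-1-(3,4-dimethoxyphenyl)propoxy}triisopropylsilane
Conditions: CBr4, PPh3, CH2Cl2, 0 °C
Reagents that add atoms: carbon tetrabromide, BrC(Br)(Br)Br
Why: Appel bromination converts a primary benzylic alcohol to the bromide under neutral conditions, which spares the acid-sensitive C7 silyl ether; the bromide is used without storage.

Step 10
Reactants: 13 {(1R,2S)-2-[4-(bromomethyl)-2,6-dimethoxyphenoxy]-1-(3,4-dimethoxyphenyl)propoxy}triisopropylsilane; 14 vinylmagnesium bromide
Product: 15 {(1R,2S)-2-(4-allyl-2,6-dimethoxyphenoxy)-1-(3,4-dimethoxyphenyl)propoxy}triisopropylsilane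
Conditions: CuI (10 mol%), THF, −20 → 0 °C
Reagents that add atoms: none
Why: Copper-catalysed cross-coupling of a benzylic bromide with a vinyl Grignard reagent is an established route to allylarenes; the low temperature limits homocoupling, and no metal hydride is present to move the double bond into conjugation.

Step 11
Reactants: 15 {(1R,2S)-2-(4-allyl-2,6-dimethoxyphenoxy)-1-(3,4-dimethoxyphenyl)propoxy}triisopropylsilane
Product: 16 (1R,2S)-2-(4-allyl-2,6-dimethoxyphenoxy)-1-(3,4-dimethoxyphenyl)propan-1-ol
Conditions: Bu4NF, THF, 0 °C → rt
Reagents that add atoms: none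
Why: Fluoride cleavage of the silyl ether releases the C7 alcohol without ionising the benzylic C–O bond, so C7 stays R; the C8 aryl ether cannot migrate.

Step 12
Reactants: 16 (1R,2S)-2-(4-allyl-2,6-dimethoxyphenoxy)-1-(3,4-dimethoxyphenyl)propan-1-ol
Product: 17 maceneolignan H [(1R,2S)-2-(4-allyl-2,6-dimethoxyphenoxy)-1-(3,4-dimethoxyphenyl)propyl acetate]
Conditions: Ac2O, pyridine, DMAP (cat.), CH2Cl2, rt
Reagents that add atoms: acetic anhydride, CC(=O)OC(C)=O
Why: DMAP-catalysed acetylation of a secondary benzylic alcohol; the basic, non-ionising conditions retain C7 and leave the allyl group untouched.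

## Compound list

1 | ethyl (S)-lactate | CCOC(=O)[C@H](C)O | starting material
2 | ethyl (2S)-2-(benzyloxy)propanoate | CCOC(=O)[C@H](C)OCc1ccccc1 | intermediate
3 | (2S)-2-(benzyloxy)-N-methoxy-N-methylpropanamide | CON(C)C(=O)[C@H](C)OCc1ccccc1 | intermediate
4 | 4-bromo-1,2-dimethoxybenzene | COc1ccc(Br)cc1OC | starting material
5 | (3,4-dimethoxyphenyl)magnesium bromide | COc1ccc([Mg]Br)cc1OC | intermediate
6 | (2S)-2-(benzyloxy)-1-(3,4-dimethoxyphenyl)propan-1-one | COc1ccc(C(=O)[C@H](C)OCc2ccccc2)cc1OC | intermediate
7 | (1R,2S)-2-(benzyloxy)-1-(3,4-dimethoxyphenyl)propan-1-ol | C[C@H](OCc1ccccc1)[C@H](O)c1ccc(OC)c(OC)c1 | intermediate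
8 | [(1R,2S)-2-(benzyloxy)-1-(3,4-dimethoxyphenyl)propoxy]triisopropylsilane | C[C@H](OCc1ccccc1)[C@H](O[Si](C(C)C)(C(C)C)C(C)C)c1ccc(OC)c(OC)c1 | intermediate
9 | (1R,2S)-1-(3,4-dimethoxyphenyl)-1-(triisopropylsilyloxy)propan-2-ol | C[C@H](O)[C@H](O[Si](C(C)C)(C(C)C)C(C)C)c1ccc(OC)c(OC)c1 | intermediate
10 | methyl 4-bromo-3,5-dimethoxybenzoate | COC(=O)c1cc(OC)c(Br)c(OC)c1 | starting material
11 | methyl 4-{[(1R,2S)-1-(3,4-dimethoxyphenyl)-1-(triisopropylsilyloxy)propan-2-yl]oxy}-3,5-dimethoxybenzoate | COC(=O)c1cc(OC)c(O[C@@H](C)[C@H](O[Si](C(C)C)(C(C)C)C(C)C)c2ccc(OC)c(OC)c2)c(OC)c1 | intermediate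
12 | (4-{[(1R,2S)-1-(3,4-dimethoxyphenyl)-1-(triisopropylsilyloxy)propan-2-yl]oxy}-3,5-dimethoxyphenyl)methanol | OCc1cc(OC)c(O[C@@H](C)[C@H](O[Si](C(C)C)(C(C)C)C(C)C)c2ccc(OC)c(OC)c2)c(OC)c1 | intermediate
13 | {(1R,2S)-2-[4-(bromomethyl)-2,6-dimethoxyphenoxy]-1-(3,4-dimethoxyphenyl)propoxy}triisopropylsilane | BrCc1cc(OC)c(O[C@@H](C)[C@H](O[Si](C(C)C)(C(C)C)C(C)C)c2ccc(OC)c(OC)c2)c(OC)c1 | intermediate
14 | vinylmagnesium bromide | C=C[Mg]Br | starting material
15 | {(1R,2S)-2-(4-allyl-2,6-dimethoxyphenoxy)-1-(3,4-dimethoxyphenyl)propoxy}triisopropylsilane | C=CCc1cc(OC)c(O[C@@H](C)[C@H](O[Si](C(C)C)(C(C)C)C(C)C)c2ccc(OC)c(OC)c2)c(OC)c1 | intermediate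
16 | (1R,2S)-2-(4-allyl-2,6-dimethoxyphenoxy)-1-(3,4-dimethoxyphenyl)propan-1-ol | C=CCc1cc(OC)c(O[C@@H](C)[C@H](O)c2ccc(OC)c(OC)c2)c(OC)c1 | intermediate
17 | maceneolignan H [(1R,2S)-2-(4-allyl-2,6-dimethoxyphenoxy)-1-(3,4-dimethoxyphenyl)propyl acetate] | C=CCc1cc(OC)c(O[C@@H](C)[C@H](OC(C)=O)c2ccc(OC)c(OC)c2)c(OC)c1 | target

## Step count and least certain steps

Total: 12 steps. Longest linear sequence: 12 steps, from 1 to 17; compounds 4, 10 and 14 enter as purchased partners.

**Step 7, the key step.** β-Hydride elimination from the palladium alkoxide may outrun reductive elimination, which would oxidise the alcohol and reduce the aryl bromide. The hindered alkoxide, next to a triisopropylsilyloxy group, may also fail to bind to a di-ortho-substituted arylpalladium centre. Slower background processes are transesterification of the methyl ester and silyl migration toward the C8 oxygen.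

Fallback: the ether is made at C8 by SN2 with inversion before ring A is attached. The fallback sets out from the Grignard reagent 5, made from 4 as in step 3, and comes back to the route at 16. Methyl (R)-lactate F1 and 4-allyl-2,6-dimethoxyphenol F2, both purchased, would be joined under Mitsunobu conditions (PPh3, DIAD, THF) to methyl (2S)-2-(4-allyl-2,6-dimethoxyphenoxy)propanoate F3. Aminolysis as in step 2 would give (2S)-2-(4-allyl-2,6-dimethoxyphenoxy)-N-methoxy-N-methylpropanamide F4. Addition of 5 would give (2S)-2-(4-allyl-2,6-dimethoxyphenoxy)-1-(3,4-dimethoxyphenyl)propan-1-one F5, and Zn(BH4)2 reduction under chelation control would give 16. This path is shorter, but its C8 centre lies alpha to an aryl ketone with an aryloxy substituent and is lost far more easily by enolisation, so it is held in reserve.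

**Step 6.** The benzylic C7–O bond on the electron-rich ring may be hydrogenolysed together with the benzyl ether, or debenzylation of the hindered C8 ether may be sluggish.

Fallback: the C8 oxygen is carried as an acetal that is removed by mild acid instead of by reduction; the fallback sets out from 1 and comes back to the route at 9. Ethyl (S)-lactate 1 would be protected with 3,4-dihydro-2H-pyran and PPTS as ethyl (2S)-2-(tetrahydro-2H-pyran-2-yloxy)propanoate F6, a pair of acetal epimers. The operations of steps 2 to 5 would then give in turn the Weinreb amide (2S)-N-methoxy-N-methyl-2-(tetrahydro-2H-pyran-2-yloxy)propanamide F7, with 5 the ketone (2S)-1-(3,4-dimethoxyphenyl)-2-(tetrahydro-2H-pyran-2-yloxy)propan-1-one F8, by chelation-controlled reduction the alcohol (1R,2S)-1-(3,4-dimethoxyphenyl)-2-(tetrahydro-2H-pyran-2-yloxy)propan-1-ol F9, and by silylation triisopropyl{(1R,2S)-1-(3,4-dimethoxyphenyl)-2-(tetrahydro-2H-pyran-2-yloxy)propoxy}silane F10. PPTS in MeOH would then remove the acetal and give 9.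

**Step 10.** Wurtz-type homocoupling of the reactive, electron-rich benzylic bromide and halogen–magnesium exchange may compete with the copper-catalysed substitution.

Fallback: the same bond is made by palladium-catalysed Stille coupling. Bromide 13 would be treated with tributyl(vinyl)stannane and Pd(PPh3)4 in toluene at 70 °C, which involves no strongly basic organometallic reagent; the fallback sets out from 13 and comes back to the route at 15.

**Step 4.** Facial selectivity may be poor if an open (Felkin-type) transition state competes with the zinc chelate, since that pathway delivers hydride to the opposite face.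

Fallback: reagent control replaces substrate control. Ketone 6 would be reduced with BH3·SMe2 and the (R)-configured 2-methyl-CBS-oxazaborolidine, the enantiomer that delivers hydride to the same face as the chelate model when ring A acts as the large group; the fallback sets out from 6 and comes back to the route at 7.

## Further compounds

F0 | step 4 | none | none
F0 | step 10 | none | none
F1 | step 7 | methyl (R)-lactate (purchased) | COC(=O)[C@@H](C)O
F2 | step 7 | 4-allyl-2,6-dimethoxyphenol (purchased) | C=CCc1cc(OC)c(O)c(OC)c1
F3 | step 7 | methyl (2S)-2-(4-allyl-2,6-dimethoxyphenoxy)propanoate | C=CCc1cc(OC)c(O[C@@H](C)C(=O)OC)c(OC)c1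
F4 | step 7 | (2S)-2-(4-allyl-2,6-dimethoxyphenoxy)-N-methoxy-N-methylpropanamide | C=CCc1cc(OC)c(O[C@@H](C)C(=O)N(C)OC)c(OC)c1
F5 | step 7 | (2S)-2-(4-allyl-2,6-dimethoxyphenoxy)-1-(3,4-dimethoxyphenyl)propan-1-one | C=CCc1cc(OC)c(O[C@@H](C)C(=O)c2ccc(OC)c(OC)c2)c(OC)c1
F6 | step 6 | ethyl (2S)-2-(tetrahydro-2H-pyran-2-yloxy)propanoate (acetal epimers) | CCOC(=O)[C@H](C)OC1CCCCO1
F7 | step 6 | (2S)-N-methoxy-N-methyl-2-(tetrahydro-2H-pyran-2-yloxy)propanamide (acetal epimers) | CON(C)C(=O)[C@H](C)OC1CCCCO1
F8 | step 6 | (2S)-1-(3,4-dimethoxyphenyl)-2-(tetrahydro-2H-pyran-2-yloxy)propan-1-one (acetal epimers) | COc1ccc(C(=O)[C@H](C)OC2CCCCO2)cc1OC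
F9 | step 6 | (1R,2S)-1-(3,4-dimethoxyphenyl)-2-(tetrahydro-2H-pyran-2-yloxy)propan-1-ol (acetal epimers) | C[C@H](OC1CCCCO1)[C@H](O)c1ccc(OC)c(OC)c1
F10 | step 6 | triisopropyl{(1R,2S)-1-(3,4-dimethoxyphenyl)-2-(tetrahydro-2H-pyran-2-yloxy)propoxy}silane (acetal epimers) | C[C@H](OC1CCCCO1)[C@H](O[Si](C(C)C)(C(C)C)C(C)C)c1ccc(OC)c(OC)c1
A1 | alternative 1 | (1R,2S)-2-(4-allyl-2,6-dimethoxyphenoxy)-1-(3,4-dimethoxyphenyl)propan-1-ol (identical with 16) | C=CCc1cc(OC)c(O[C@@H](C)[C@H](O)c2ccc(OC)c(OC)c2)c(OC)c1
A2 | alternative 1 | (S)-2-(4-allyl-2,6-dimethoxyphenoxy)propanal | C=CCc1cc(OC)c(O[C@@H](C)C=O)c(OC)c1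
A3 | alternative 1 | (3,4-dimethoxyphenyl)titanium triisopropoxide | COc1ccc([Ti](OC(C)C)(OC(C)C)OC(C)C)cc1OC
A4 | alternative 2 | (1R,2S)-2-(4-bromo-2,6-dimethoxyphenoxy)-1-(3,4-dimethoxyphenyl)propan-1-ol | COc1cc(Br)cc(OC)c1O[C@@H](C)[C@H](O)c1ccc(OC)c(OC)c1
A5 | alternative 2 | 5-bromo-2-{[(1Z)-1-(3,4-dimethoxyphenyl)prop-1-en-2-yl]oxy}-1,3-dimethoxybenzene | COc1ccc(/C=C(/C)Oc2c(OC)cc(Br)cc2OC)cc1OC
A6 | alternative 3 | (1R,2S)-2-(4-allyl-2,6-dimethoxyphenoxy)-1-(4-hydroxy-3-methoxyphenyl)propyl acetate | C=CCc1cc(OC)c(O[C@@H](C)[C@H](OC(C)=O)c2ccc(O)c(OC)c2)c(OC)c1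
A7 | alternative 3 | 4-[(2S)-2-(4-allyl-2,6-dimethoxyphenoxy)propyl]-2-methoxyphenol | C=CCc1cc(OC)c(O[C@@H](C)Cc2ccc(O)c(OC)c2)c(OC)c1
A8 | alternative 3 | 4-[(2S)-2-(4-allyl-2,6-dimethoxyphenoxy)propylidene]-2-methoxycyclohexa-2,5-dien-1-one (exocyclic alkene geometry unspecified) | C=CCc1cc(OC)c(O[C@@H](C)C=C2C=CC(=O)C(OC)=C2)c(OC)c1
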